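**Retrosynthetic overview**
1. The target ⇐ its deca-O-benzyl ether (hydrogenolysis) ⇐ loss of CO (solid-state Norrish type I photodecarbonylation) from an all-equatorial 2,3,5,6-tetraaryloxan-4-one; the oxolane C3–C4 bond is made last and the five-membered ring comes from a six-membered one.
2. Enabling feature: oxolane C3 (bearing the dihydrobenzofuran-4-yl group) and C4 (bearing the 3,5-dihydroxyphenyl group) are both benzylic CH carbons, each flanked by an O-bonded benzylic carbon (C2, C5, each with a 4-hydroxyphenyl group), and the ring is 2,3-trans/3,4-cis/4,5-trans. A carbonyl inserted between C3 and C4 gives a Maitland–Japp-type oxan-4-one whose all-equatorial chair has exactly this pattern (3,5-cis-diequatorial = 3,4-cis) and whose two α-carbons are benzylic, as photodecarbonylation requires.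
3. Oxan-4-one ⇐ Fukuyama coupling of the benzylic zinc reagent of the bis(dihydrobenzofuran) with an Evans-aldol thioester, Knoevenagel condensation with 4-(benzyloxy)benzaldehyde, oxa-Michael closure and α-epimerisation; only the aldol carbinol (future oxolane C5) needs reagent control.
4. Both trans-dihydrobenzofurans ⇐ Rh(II)-catalysed donor/donor-carbene C–H insertion into 4-(benzyloxy)benzyl aryl ethers (opposite catalyst antipodes), then one acid-mediated cis→trans epimerisation; the diaryl ketones come from a Grignard addition/oxidation and from an aryllithium opening of a phthalide.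
5. Order of ring formation: dihydrobenzofuran B, dihydrobenzofuran A, temporary oxan-4-one, oxolane.

Key step: step 24

Assumption: the structure is taken exactly as written in the SMILES, i.e. dihydrobenzofuran B is linked through C5 and hydroxylated at C7 (catechol-type ring), and all ten phenols are carried as benzyl ethers.

Abbreviations in names: Ar = 4-(benzyloxy)phenyl; Res = 3,5-bis(benzyloxy)phenyl; DBF-B = 7-(benzyloxy)-2-Ar-3-Res-2,3-dihydro-1-benzofuran-5-yl; AB = (2S,3S)-6-(benzyloxy)-2-Ar-3-[(2R,3R)-DBF-B]-2,3-dihydro-1-benzofuran-4-yl; TBDPS = tert-butyldiphenylsilyl; TES = triethylsilyl. Oxolane numbering: O1, C2 (Ar, next to C3), C3 (AB), C4 (Res), C5 (Ar).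

**Step 1**
Reactants: 1 5-bromo-2,3-dihydroxybenzaldehyde
Product: 2 3-(benzyloxy)-5-bromo-2-hydroxybenzaldehyde
Conditions: NaH (2.2 equiv), DMSO, 20 °C; BnBr (1.0 equiv); aq. HCl
Reagents that add atoms: benzyl bromide BrCc1ccccc1
Why: Williamson etherification of the dianion, in which the 2-phenoxide is held in a chelate with the formyl group so that the free 3-phenoxide should take the single equivalent of benzyl bromide.

**Step 2**
Reactants: 2 3-(benzyloxy)-5-bromo-2-hydroxybenzaldehyde; 3 4-(benzyloxy)benzyl chloride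
Product: 4 3-(benzyloxy)-5-bromo-2-{[4-(benzyloxy)benzyl]oxy}benzaldehyde
Conditions: K2CO3, KI (cat.), DMF, 60 °C
Reagents that add atoms: none
Why: Williamson etherification of the remaining ortho-formyl phenol installs the 4-(benzyloxy)benzyl ether whose OCH2 group is the later carbene insertion site and ends as C2 (with its aryl group) of dihydrobenzofuran B.

**Step 3**
Reactants: 4 3-(benzyloxy)-5-bromo-2-{[4-(benzyloxy)benzyl]oxy}benzaldehyde; 5 1,3-bis(benzyloxy)-5-bromobenzene
Product: 7 racemic [3-(benzyloxy)-5-bromo-2-{[4-(benzyloxy)benzyl]oxy}phenyl](Res)methanol, via arylmagnesium bromide 6 (not isolated)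
Conditions: 5, Mg, I2 (cat.), THF, 50 °C; then 4, THF, 0 °C; aqueous work-up
Reagents that add atoms: none
Why: Grignard addition to the aldehyde is far faster than halogen–metal exchange at the aryl bromide at 0 °C, and the new carbinol centre is removed in the next step, so its configuration does not matter.

**Step 4**
Reactants: 7 racemic diaryl carbinol
Product: 8 [3-(benzyloxy)-5-bromo-2-{[4-(benzyloxy)benzyl]oxy}phenyl](Res)methanone
Conditions: Dess–Martin periodinane, CH2Cl2, 20 °C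
Reagents that add atoms: none
Why: Dess–Martin oxidation of a diaryl carbinol to the benzophenone is mild enough for the aryl bromide and the benzylic ethers.

**Step 5**
Reactants: 8 diaryl ketone
Product: 9 hydrazone of ketone 8 (E/Z mixture)
Conditions: N2H4·H2O (10 equiv), AcOH (cat.), EtOH, 80 °C
Reagents that add atoms: hydrazine NN
Why: Hydrazone condensation of a mono-ortho-substituted benzophenone proceeds under standard acid catalysis, and the ethers and the aryl bromide are inert to hydrazine.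

**Step 6**
Reactants: 9 hydrazone of ketone 8
Product: 11 (2S,3R)-7-(benzyloxy)-5-bromo-2-Ar-3-Res-2,3-dihydro-1-benzofuran (2,3-cis), via diaryldiazomethane 10 (not isolated)
Conditions: MnO2, CH2Cl2, 0 °C, filtration; then Rh2(R-PTAD)4 (1 mol%), CH2Cl2, −40 → 0 °C
Reagents that add atoms: none
Why: MnO2 dehydrogenates the hydrazone to the diaryldiazomethane and the Rh(II) donor/donor carbene undergoes intramolecular 1,5 C–H insertion into the doubly activated OCH2Ar bond, the chiral carboxylate catalyst fixing C3 as R (the antipode is exchanged with that of step 13 if the sense found is the reverse) while the kinetic cis C2 centre is corrected in step 14.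

**Step 7**
Reactants: 12 5,7-dimethoxy-2-benzofuran-1(3H)-one (5,7-dimethoxyphthalide)
Product: 13 5,7-dihydroxy-2-benzofuran-1(3H)-one
Conditions: BBr3 (3 equiv), CH2Cl2, −78 → 20 °C; H2O
Reagents that add atoms: none
Why: Lewis-acid O-demethylation of aryl methyl ethers with BBr3 leaves the phthalide lactone intact.

**Step 8**
Reactants: 13 5,7-dihydroxy-2-benzofuran-1(3H)-one
Product: 14 5-(benzyloxy)-7-hydroxy-2-benzofuran-1(3H)-one
Conditions: BnBr (1.05 equiv), K2CO3 (1.1 equiv), acetone, 50 °C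
Reagents that add atoms: benzyl bromide BrCc1ccccc1
Why: Selective Williamson etherification, because the 7-hydroxyl is hydrogen-bonded to the lactone carbonyl whereas the 5-hydroxyl, para to the carbonyl-bearing carbon, is the more acidic and accessible one.

**Step 9**
Reactants: 14 5-(benzyloxy)-7-hydroxy-2-benzofuran-1(3H)-one; 3 4-(benzyloxy)benzyl chloride
Product: 15 5-(benzyloxy)-7-{[4-(benzyloxy)benzyl]oxy}-2-benzofuran-1(3H)-one
Conditions: K2CO3, KI (cat.), DMF, 70 °C
Reagents that add atoms: none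
Why: Williamson etherification of the remaining chelated phenol under more forcing conditions places the insertion handle ortho to the carbonyl carbon that becomes C3 of dihydrobenzofuran A.

**Step 10**
Reactants: 11 cis-5-bromodihydrobenzofuran; 15 phthalide
Product: 17 [4-(benzyloxy)-2-{[4-(benzyloxy)benzyl]oxy}-6-(hydroxymethyl)phenyl][(2S,3R)-DBF-B]methanone (open form of its lactol), via aryllithium 16 (not isolated)
Conditions: n-BuLi (1.05 equiv), THF, −78 °C; then 15, −78 → −40 °C; H2O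
Reagents that add atoms: none
Why: Bromine–lithium exchange followed by acyl addition to the phthalide stops at the lithium lactolate, so work-up gives the diaryl ketone with the benzylic alcohol carbon (the later oxolane C3) already in place, and no stereocentre is formed or touched.

**Step 11**
Reactants: 17 keto alcohol
Product: 18 TBDPS ether of 17
Conditions: TBDPSCl, imidazole, DMF, 20 °C
Reagents that add atoms: tert-butyl(chloro)diphenylsilane CC(C)(C)[Si](Cl)(c1ccccc1)c1ccccc1
Why: Silylation of the primary alcohol removes the lactol equilibrium, protects the alcohol from MnO2, keeps a nucleophilic hydroxyl away from the benzylic cation of step 14, and its bulk disfavours oxonium ylide formation in step 13.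

**Step 12**
Reactants: 18 silyl ether ketone
Product: 19 hydrazone of ketone 18 (E/Z mixture)
Conditions: anhydrous N2H4 (excess), AcOH (cat.), n-BuOH, 110 °C, sealed tube
Reagents that add atoms: hydrazine NN
Why: Hydrazone condensation, here on a di-ortho-substituted benzophenone, is driven by excess hydrazine at elevated temperature, which aryl benzyl ethers and the TBDPS ether tolerate.

**Step 13**
Reactants: 19 hydrazone of ketone 18
Product: 21 (2R,3S)-6-(benzyloxy)-2-Ar-3-[(2S,3R)-DBF-B]-4-{[(TBDPS)oxy]methyl}-2,3-dihydro-1-benzofuran (both rings cis), via diazo compound 20 (not isolated)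
Conditions: MnO2, CH2Cl2, 0 °C, filtration; then Rh2(S-PTAD)4 (2 mol%), CH2Cl2, −40 → 0 °C
Reagents that add atoms: none
Why: The same hydrazone oxidation and Rh(II)-catalysed intramolecular C–H insertion of a donor/donor carbene as in step 6, now with the enantiomeric catalyst so that C3 of ring A is set as S (opposite topicity to ring B), the only 1,5-related activated C–H bond being that of the ortho OCH2Ar group.

**Step 14**
Reactants: 21 cis,cis-bis(dihydrobenzofuran)
Product: 22 (2S,3S)-6-(benzyloxy)-2-Ar-3-[(2R,3R)-DBF-B]-4-{[(TBDPS)oxy]methyl}-2,3-dihydro-1-benzofuran (both rings trans; AB-CH2OTBDPS)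
Conditions: TFA (10 equiv), CH2Cl2, 0 → 20 °C
Reagents that add atoms: none
Why: Brønsted-acid epimerisation at C2 of both rings by reversible ionisation of the 4-alkoxybenzylic C2–O bond (quinone-methide-like cation, recapture by the phenol) is stereoconvergent towards the more stable trans isomers and leaves the catalyst-set C3 centres untouched.

**Step 15**
Reactants: 22 trans,trans silyl ether
Product: 23 AB-methanol
Conditions: TBAF, THF, 20 °C
Reagents that add atoms: none
Why: Fluoride cleavage of the silyl ether is orthogonal to the aryl benzyl ethers and the dihydrobenzofurans.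

**Step 16**
Reactants: 23 AB-methanol
Product: 24 AB-methyl bromide (4-(bromomethyl) compound)
Conditions: CBr4, PPh3, CH2Cl2, 0 °C
Reagents that add atoms: carbon tetrabromide BrC(Br)(Br)Br
Why: Appel bromination converts the primary benzylic alcohol under neutral conditions that do not ionise the dihydrobenzofuran C2–O bonds.

**Step 17**
Reactants: 25 2-[3,5-bis(benzyloxy)phenyl]acetic acid; 26 (4S)-4-benzyl-1,3-oxazolidin-2-one
Product: 27 (4S)-4-benzyl-3-[(Res)acetyl]-1,3-oxazolidin-2-one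
Conditions: DCC, DMAP (cat.), CH2Cl2, 0 → 20 °C
Reagents that add atoms: none
Why: Carbodiimide (Steglich-type) N-acylation of the oxazolidinone with an arylacetic acid gives the imide without a strong base.

**Step 18**
Reactants: 27 N-arylacetyl oxazolidinone; 28 4-(benzyloxy)benzaldehyde
Product: 30 (4S)-4-benzyl-3-[(2S,3S)-3-Ar-3-hydroxy-2-Res-propanoyl]-1,3-oxazolidin-2-one, via boron enolate 29 (not isolated)
Conditions: Bu2BOTf, iPr2NEt, CH2Cl2, 0 °C; then 28, −78 → 0 °C; pH 7 buffer, MeOH, 30% H2O2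
Reagents that add atoms: none
Why: Evans syn-aldol reaction, in which the Z-boron enolate adds to the aldehyde through a closed Zimmerman–Traxler transition state on the face opposite the auxiliary benzyl group, setting the carbinol centre as S (the future oxolane C5), the α-centre being provisional.

**Step 19**
Reactants: 30 aldol adduct
Product: 31 TES ether of 30
Conditions: TESOTf, 2,6-lutidine, CH2Cl2, −78 → 0 °C
Reagents that add atoms: triethylsilyl triflate CC[Si](CC)(CC)OS(=O)(=O)C(F)(F)F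
Why: Silylation of the aldol hydroxyl blocks retro-aldol cleavage in the following basic steps.

**Step 20**
Reactants: 31 silylated aldol imide
Product: 32 S-ethyl (2S,3S)-3-Ar-2-Res-3-[(triethylsilyl)oxy]propanethioate
Conditions: EtSH (3 equiv), n-BuLi (2.5 equiv), THF, 0 °C; aqueous work-up
Reagents that add atoms: ethanethiol CCS
Why: Thiolate cleavage of the N-acyloxazolidinone at the exocyclic carbonyl gives the thioester needed for ketone synthesis and returns the auxiliary.

**Step 21**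
Reactants: 24 AB-methyl bromide; 32 thioester
Product: 34 (3S,4S)-1-AB-4-Ar-3-Res-4-[(triethylsilyl)oxy]butan-2-one, via benzylzinc bromide 33 (not isolated)
Conditions: Zn dust, LiCl, THF, 20 °C; then 32, PdCl2(PPh3)2 (5 mol%), THF/toluene, 20 °C; aqueous work-up
Reagents that add atoms: none
Why: Zinc inserts selectively into the benzylic C–Br bond and the Pd-catalysed Fukuyama coupling of the benzylzinc reagent with the thioester gives the ketone without over-addition, the non-basic organozinc leaving the acidic α-aryl centre and the silyl ether alone.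

**Step 22**
Reactants: 34 β-silyloxy ketone; 28 4-(benzyloxy)benzaldehyde
Product: 35 (5S)-2-AB-1,5-di-Ar-4-Res-5-[(triethylsilyl)oxy]pent-1-en-3-one (E/Z mixture; C4 epimers, both of which converge in step 23)
Conditions: piperidine (0.3 equiv), AcOH (0.3 equiv), 4 Å MS, toluene, 70 °C
Reagents that add atoms: none
Why: Knoevenagel-type (Claisen–Schmidt) condensation under amine/acid catalysis can only occur at the methylene between the carbonyl group and the benzofuran ring, the other α-carbon being tertiary, and the silyl ether prevents retro-aldol loss of the fixed carbinol centre.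

**Step 23**
Reactants: 35 silyloxy enone
Product: 37 (2S,3R,5S,6R)-5-AB-2,6-di-Ar-3-Res-oxan-4-one (all four aryl groups equatorial), via hydroxy enone 36 (not isolated)
Conditions: TBAF (1.1 equiv), THF, 0 → 20 °C; then DBU (0.2 equiv), 20 °C
Reagents that add atoms: none
Why: Desilylation frees the alkoxide, which closes the ring by 6-endo-trig oxa-Michael addition (the second half of a Maitland–Japp oxan-4-one synthesis) through a chair with the aryl groups equatorial (2,6-cis), and DBU-mediated enolisation then epimerises C3 and C5 so that the fixed C2 centre dictates the all-equatorial isomer.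

**Step 24**
Reactants: 37 all-equatorial tetraaryloxan-4-one
Product: 38 (2R,3S,4R,5S)-3-AB-2,5-di-Ar-4-Res-oxolane
Conditions: hν (λ > 300 nm, Pyrex-filtered medium-pressure Hg lamp), crystalline 37 as a stirred suspension in water (0.05% CTAB), 10 °C, argon
Reagents that add atoms: none
Why: Proposed new method: n→π* excitation of the oxanone carbonyl triggers Norrish type I cleavage of one benzylic C–C(O) bond, loss of CO from the acyl radical and recombination of the resulting 1,5-bis(benzylic) biradical, so that the six-membered ring contracts to the oxolane by forming the C3–C4 bond. The closest known reaction type is the stereospecific solid-state photodecarbonylation of crystalline ketones that carry radical-stabilising groups on both α-carbons, including 2,6-diarylcyclohexanone derivatives that contract to 1,2-diarylcyclopentanes; its use on a 3,5-diaryloxan-4-one is new. The oxolane is closed by intramolecular radical–radical combination of the 1,5-biradical to a five-membered ring. C3 and C4 are re-formed with retention because the rigid lattice forbids rotation of the radical centres before least-motion closure, and C2 and C5 are never touched, so the 2,3-trans/3,5-cis/5,6-trans oxanone is translated into the 2,3-trans/3,4-cis/4,5-trans oxolane. The step needs α-cleavage to win over other photoreactions (both α-carbons are benzylic, there is no abstractable γ-hydrogen, and light above 300 nm excites only the ketone) and ring closure to win over disproportionation and stereochemical scrambling, which the solid state should secure.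

**Step 25**
Reactants: 38 deca-O-benzyl derivative of the target
Product: 39 target
Conditions: H2 (1 atm), 10% Pd/C (acid-free), EtOAc/MeOH (1:1), 20 °C
Reagents that add atoms: none
Why: Catalytic hydrogenolysis cleaves the ten aryl benzyl ethers under neutral conditions much faster than the secondary benzylic C–O bonds of the oxolane and dihydrobenzofuran rings, and avoids acid, to which 4-hydroxybenzylic ethers of this kind are sensitive.

**Compound list**
1 | 5-bromo-2,3-dihydroxybenzaldehyde | O=Cc1cc(Br)cc(O)c1O | starting material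
2 | 3-(benzyloxy)-5-bromo-2-hydroxybenzaldehyde | O=Cc1cc(Br)cc(OCc2ccccc2)c1O | intermediate
3 | 4-(benzyloxy)benzyl chloride | ClCc1ccc(OCc2ccccc2)cc1 | starting material
4 | 3-(benzyloxy)-5-bromo-2-{[4-(benzyloxy)benzyl]oxy}benzaldehyde | O=Cc1cc(Br)cc(OCc2ccccc2)c1OCc1ccc(OCc2ccccc2)cc1 | intermediate
5 | 1,3-bis(benzyloxy)-5-bromobenzene | Brc1cc(OCc2ccccc2)cc(OCc2ccccc2)c1 | starting material
6 | [3,5-bis(benzyloxy)phenyl]magnesium bromide (not isolated) | Br[Mg]c1cc(OCc2ccccc2)cc(OCc2ccccc2)c1 | intermediate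
7 | racemic [3-(benzyloxy)-5-bromo-2-{[4-(benzyloxy)benzyl]oxy}phenyl](Res)methanol | OC(c1cc(OCc2ccccc2)cc(OCc2ccccc2)c1)c1cc(Br)cc(OCc2ccccc2)c1OCc1ccc(OCc2ccccc2)cc1 | intermediate
8 | [3-(benzyloxy)-5-bromo-2-{[4-(benzyloxy)benzyl]oxy}phenyl](Res)methanone | O=C(c1cc(OCc2ccccc2)cc(OCc2ccccc2)c1)c1cc(Br)cc(OCc2ccccc2)c1OCc1ccc(OCc2ccccc2)cc1 | intermediate
9 | hydrazone of ketone 8 (E/Z mixture) | NN=C(c1cc(OCc2ccccc2)cc(OCc2ccccc2)c1)c1cc(Br)cc(OCc2ccccc2)c1OCc1ccc(OCc2ccccc2)cc1 | intermediate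
10 | diaryldiazomethane from 9 (not isolated) | [N-]=[N+]=C(c1cc(OCc2ccccc2)cc(OCc2ccccc2)c1)c1cc(Br)cc(OCc2ccccc2)c1OCc1ccc(OCc2ccccc2)cc1 | intermediate
11 | (2S,3R)-7-(benzyloxy)-5-bromo-2-Ar-3-Res-2,3-dihydro-1-benzofuran (cis) | Brc1cc(OCc2ccccc2)c2c(c1)[C@@H](c1cc(OCc3ccccc3)cc(OCc3ccccc3)c1)[C@@H](c1ccc(OCc3ccccc3)cc1)O2 | intermediate
12 | 5,7-dimethoxy-2-benzofuran-1(3H)-one | O=C1OCc2cc(OC)cc(OC)c21 | starting material
13 | 5,7-dihydroxy-2-benzofuran-1(3H)-one | O=C1OCc2cc(O)cc(O)c21 | intermediate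
14 | 5-(benzyloxy)-7-hydroxy-2-benzofuran-1(3H)-one | O=C1OCc2cc(OCc3ccccc3)cc(O)c21 | intermediate
15 | 5-(benzyloxy)-7-{[4-(benzyloxy)benzyl]oxy}-2-benzofuran-1(3H)-one | O=C1OCc2cc(OCc3ccccc3)cc(OCc3ccc(OCc4ccccc4)cc3)c21 | intermediate
16 | (2S,3R)-DBF-B-lithium (not isolated) | [Li]c1cc(OCc2ccccc2)c2c(c1)[C@@H](c1cc(OCc3ccccc3)cc(OCc3ccccc3)c1)[C@@H](c1ccc(OCc3ccccc3)cc1)O2 | intermediate
17 | [4-(benzyloxy)-2-{[4-(benzyloxy)benzyl]oxy}-6-(hydroxymethyl)phenyl][(2S,3R)-DBF-B]methanone | OCc1cc(OCc2ccccc2)cc(OCc2ccc(OCc3ccccc3)cc2)c1C(=O)c1cc(OCc2ccccc2)c2c(c1)[C@@H](c1cc(OCc3ccccc3)cc(OCc3ccccc3)c1)[C@@H](c1ccc(OCc3ccccc3)cc1)O2 | intermediate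
18 | TBDPS ether of 17 | CC(C)(C)[Si](c1ccccc1)(c1ccccc1)OCc1cc(OCc2ccccc2)cc(OCc2ccc(OCc3ccccc3)cc2)c1C(=O)c1cc(OCc2ccccc2)c2c(c1)[C@@H](c1cc(OCc3ccccc3)cc(OCc3ccccc3)c1)[C@@H](c1ccc(OCc3ccccc3)cc1)O2 | intermediate
19 | hydrazone of ketone 18 (E/Z mixture) | CC(C)(C)[Si](c1ccccc1)(c1ccccc1)OCc1cc(OCc2ccccc2)cc(OCc2ccc(OCc3ccccc3)cc2)c1C(=NN)c1cc(OCc2ccccc2)c2c(c1)[C@@H](c1cc(OCc3ccccc3)cc(OCc3ccccc3)c1)[C@@H](c1ccc(OCc3ccccc3)cc1)O2 | intermediate
20 | diazo compound from 19 (not isolated) | CC(C)(C)[Si](c1ccccc1)(c1ccccc1)OCc1cc(OCc2ccccc2)cc(OCc2ccc(OCc3ccccc3)cc2)c1C(=[N+]=[N-])c1cc(OCc2ccccc2)c2c(c1)[C@@H](c1cc(OCc3ccccc3)cc(OCc3ccccc3)c1)[C@@H](c1ccc(OCc3ccccc3)cc1)O2 | intermediate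
21 | (2R,3S)-6-(benzyloxy)-2-Ar-3-[(2S,3R)-DBF-B]-4-{[(TBDPS)oxy]methyl}-2,3-dihydro-1-benzofuran (cis,cis) | c1ccccc1COc1ccc([C@@H]2Oc3cc(OCc4ccccc4)cc(CO[Si](c4ccccc4)(c4ccccc4)C(C)(C)C)c3[C@@H]2c2cc(OCc4ccccc4)c3c(c2)[C@@H](c2cc(OCc4ccccc4)cc(OCc4ccccc4)c2)[C@@H](c2ccc(OCc4ccccc4)cc2)O3)cc1 | intermediate
22 | AB-CH2OTBDPS (trans,trans) | c1ccccc1COc1ccc([C@H]2Oc3cc(OCc4ccccc4)cc(CO[Si](c4ccccc4)(c4ccccc4)C(C)(C)C)c3[C@@H]2c2cc(OCc4ccccc4)c3c(c2)[C@@H](c2cc(OCc4ccccc4)cc(OCc4ccccc4)c2)[C@H](c2ccc(OCc4ccccc4)cc2)O3)cc1 | intermediate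
23 | AB-methanol | c1ccccc1COc1ccc([C@H]2Oc3cc(OCc4ccccc4)cc(CO)c3[C@@H]2c2cc(OCc4ccccc4)c3c(c2)[C@@H](c2cc(OCc4ccccc4)cc(OCc4ccccc4)c2)[C@H](c2ccc(OCc4ccccc4)cc2)O3)cc1 | intermediate
24 | AB-methyl bromide | c1ccccc1COc1ccc([C@H]2Oc3cc(OCc4ccccc4)cc(CBr)c3[C@@H]2c2cc(OCc4ccccc4)c3c(c2)[C@@H](c2cc(OCc4ccccc4)cc(OCc4ccccc4)c2)[C@H](c2ccc(OCc4ccccc4)cc2)O3)cc1 | intermediate
25 | 2-[3,5-bis(benzyloxy)phenyl]acetic acid | OC(=O)Cc1cc(OCc2ccccc2)cc(OCc2ccccc2)c1 | starting material
26 | (4S)-4-benzyl-1,3-oxazolidin-2-one | O=C1OC[C@H](Cc2ccccc2)N1 | starting material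
27 | (4S)-4-benzyl-3-[(Res)acetyl]-1,3-oxazolidin-2-one | O=C1OC[C@H](Cc2ccccc2)N1C(=O)Cc1cc(OCc2ccccc2)cc(OCc2ccccc2)c1 | intermediate
28 | 4-(benzyloxy)benzaldehyde | O=Cc1ccc(OCc2ccccc2)cc1 | starting material
29 | (Z)-dibutylboron enolate of 27 (not isolated) | CCCCB(CCCC)O/C(=C\c1cc(OCc2ccccc2)cc(OCc2ccccc2)c1)N1[C@@H](Cc2ccccc2)COC1=O | intermediate
30 | (4S)-4-benzyl-3-[(2S,3S)-3-Ar-3-hydroxy-2-Res-propanoyl]-1,3-oxazolidin-2-one | O=C1OC[C@H](Cc2ccccc2)N1C(=O)[C@@H](c1cc(OCc2ccccc2)cc(OCc2ccccc2)c1)[C@H](O)c1ccc(OCc2ccccc2)cc1 | intermediate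
31 | TES ether of 30 | O=C1OC[C@H](Cc2ccccc2)N1C(=O)[C@@H](c1cc(OCc2ccccc2)cc(OCc2ccccc2)c1)[C@H](O[Si](CC)(CC)CC)c1ccc(OCc2ccccc2)cc1 | intermediate
32 | S-ethyl (2S,3S)-3-Ar-2-Res-3-[(triethylsilyl)oxy]propanethioate | CCSC(=O)[C@@H](c1cc(OCc2ccccc2)cc(OCc2ccccc2)c1)[C@H](O[Si](CC)(CC)CC)c1ccc(OCc2ccccc2)cc1 | intermediate
33 | AB-methylzinc bromide (not isolated) | c1ccccc1COc1ccc([C@H]2Oc3cc(OCc4ccccc4)cc(C[Zn]Br)c3[C@@H]2c2cc(OCc4ccccc4)c3c(c2)[C@@H](c2cc(OCc4ccccc4)cc(OCc4ccccc4)c2)[C@H](c2ccc(OCc4ccccc4)cc2)O3)cc1 | intermediate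
34 | (3S,4S)-1-AB-4-Ar-3-Res-4-[(triethylsilyl)oxy]butan-2-one | c1ccccc1COc1ccc([C@H]2Oc3cc(OCc4ccccc4)cc(CC(=O)[C@@H](c5cc(OCc6ccccc6)cc(OCc6ccccc6)c5)[C@H](O[Si](CC)(CC)CC)c5ccc(OCc6ccccc6)cc5)c3[C@@H]2c2cc(OCc4ccccc4)c3c(c2)[C@@H](c2cc(OCc4ccccc4)cc(OCc4ccccc4)c2)[C@H](c2ccc(OCc4ccccc4)cc2)O3)cc1 | intermediate
35 | (5S)-2-AB-1,5-di-Ar-4-Res-5-[(triethylsilyl)oxy]pent-1-en-3-one (E/Z, C4 epimers) | c1ccccc1COc1ccc([C@H]2Oc3cc(OCc4ccccc4)cc(C(=Cc5ccc(OCc6ccccc6)cc5)C(=O)C(c5cc(OCc6ccccc6)cc(OCc6ccccc6)c5)[C@H](O[Si](CC)(CC)CC)c5ccc(OCc6ccccc6)cc5)c3[C@@H]2c2cc(OCc4ccccc4)c3c(c2)[C@@H](c2cc(OCc4ccccc4)cc(OCc4ccccc4)c2)[C@H](c2ccc(OCc4ccccc4)cc2)O3)cc1 | intermediate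
36 | (5S)-2-AB-1,5-di-Ar-5-hydroxy-4-Res-pent-1-en-3-one (not isolated) | c1ccccc1COc1ccc([C@H]2Oc3cc(OCc4ccccc4)cc(C(=Cc5ccc(OCc6ccccc6)cc5)C(=O)C(c5cc(OCc6ccccc6)cc(OCc6ccccc6)c5)[C@H](O)c5ccc(OCc6ccccc6)cc5)c3[C@@H]2c2cc(OCc4ccccc4)c3c(c2)[C@@H](c2cc(OCc4ccccc4)cc(OCc4ccccc4)c2)[C@H](c2ccc(OCc4ccccc4)cc2)O3)cc1 | intermediate
37 | (2S,3R,5S,6R)-5-AB-2,6-di-Ar-3-Res-oxan-4-one | c1ccccc1COc1ccc([C@H]2Oc3cc(OCc4ccccc4)cc([C@@H]4C(=O)[C@H](c5cc(OCc6ccccc6)cc(OCc6ccccc6)c5)[C@@H](c5ccc(OCc6ccccc6)cc5)O[C@H]4c4ccc(OCc5ccccc5)cc4)c3[C@@H]2c2cc(OCc4ccccc4)c3c(c2)[C@@H](c2cc(OCc4ccccc4)cc(OCc4ccccc4)c2)[C@H](c2ccc(OCc4ccccc4)cc2)O3)cc1 | intermediate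
38 | (2R,3S,4R,5S)-3-AB-2,5-di-Ar-4-Res-oxolane | c1ccccc1COc1ccc([C@H]2Oc3cc(OCc4ccccc4)cc([C@@H]4[C@H](c5cc(OCc6ccccc6)cc(OCc6ccccc6)c5)[C@@H](c5ccc(OCc6ccccc6)cc5)O[C@H]4c4ccc(OCc5ccccc5)cc4)c3[C@@H]2c2cc(OCc4ccccc4)c3c(c2)[C@@H](c2cc(OCc4ccccc4)cc(OCc4ccccc4)c2)[C@H](c2ccc(OCc4ccccc4)cc2)O3)cc1 | intermediate
39 | (2R,3S,4R,5S)-2,5-bis(4-hydroxyphenyl)-4-(3,5-dihydroxyphenyl)-3-{(2S,3S)-6-hydroxy-2-(4-hydroxyphenyl)-3-[(2R,3R)-3-(3,5-dihydroxyphenyl)-7-hydroxy-2-(4-hydroxyphenyl)-2,3-dihydro-1-benzofuran-5-yl]-2,3-dihydro-1-benzofuran-4-yl}oxolane | Oc1ccc([C@H]2Oc3cc(O)cc([C@@H]4[C@H](c5cc(O)cc(O)c5)[C@@H](c5ccc(O)cc5)O[C@H]4c4ccc(O)cc4)c3[C@@H]2c2cc(O)c3c(c2)[C@@H](c2cc(O)cc(O)c2)[C@H](c2ccc(O)cc2)O3)cc1 | target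

**Totals**
Total step count: 25. Longest linear sequence: 18 steps (steps 1–6, 10–16, 21–25).

**Steps most likely to fail**

Step 24 (proposed new method). If 37 cannot be obtained crystalline, or the lattice softens as product accumulates, the 1,5-biradical can rotate before it closes and the stereochemical memory at the two benzylic carbons is lost; disproportionation of the biradical to ring-opened alkenes can also compete. The fallback uses known chemistry, sets out from bromide 24 and comes back at 38. Michaelis–Arbuzov reaction of 24 with triethyl phosphite gives diethyl (AB-methyl)phosphonate F1. Horner–Wadsworth–Emmons olefination of F1 with aldehyde 28 (KOtBu, THF) gives the (E)-4-[4-(benzyloxy)styryl] bis(dihydrobenzofuran) F2. Anodic oxidation of F2 with an excess of commercial (E)-3,4′,5-tris(benzyloxy)stilbene (c1ccccc1COc1ccc(/C=C/c2cc(OCc3ccccc3)cc(OCc3ccccc3)c2)cc1) in wet acetonitrile (LiClO4, carbon anode, controlled potential) follows the known dehydrodimerisation of 4-alkoxystilbenes, in which 8–8′ coupling of the radical cations and capture of one molecule of water by the two 4-alkoxybenzylic cations gives 2,3,4,5-tetraaryloxolanes. This route has no stereochemical relay, so 38 would have to be separated from the homodimers and from its oxolane diastereomers.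

Step 12. Condensation may fail at the di-ortho-substituted, electron-rich diaryl ketone, or the forcing conditions may lead to azine formation or loss of the silyl ether. The fallback sets out from 18 and comes back at 22. Oxidative removal of the 4-(benzyloxy)benzyl group ortho to the carbonyl with DDQ (CH2Cl2/H2O) gives the o-hydroxy ketone F3, and NaBH4 reduction gives the o-hydroxybenzhydrol F4. Treatment of F4 with [4-(benzyloxy)benzyl]dimethylsulfonium chloride F5 (from 3 and dimethyl sulfide) and Cs2CO3 generates the o-quinone methide and the sulfur ylide, whose known [4+1] annulation gives the trans-2,3-dihydrobenzofuran silyl ether F6 (ring A trans, ring B still cis). This substrate-controlled route does not differentiate the C3 epimers of ring A, so they are separated (or a chiral sulfonium salt is used); the TFA treatment of step 14 then converts F6 into 22.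

Step 23. Under the basic fluoride conditions the liberated alkoxide may undergo retro-aldol cleavage or β-elimination faster than it adds to the enone, which erases the only fixed stereocentre of the future oxolane. Prolonged equilibration through ring-opening on both sides would have the same effect, and equilibration to the all-equatorial isomer may remain incomplete. The fallback sets out from 34 and comes back at 37. HF·pyridine removes the triethylsilyl group of 34 to give the β-hydroxy ketone F7. F7, aldehyde 28, TMSOTf and iPr2NEt at −78 °C follow the oxocarbenium variant of the Maitland–Japp synthesis (in situ silyl enol ether, oxocarbenium ion from the hemiacetal, intramolecular Mukaiyama-type aldol closure to the 2,6-cis oxan-4-one), and brief DBU treatment completes the equilibration to 37.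

**Further compounds**
F1 | step 24 | diethyl (AB-methyl)phosphonate | c1ccccc1COc1ccc([C@H]2Oc3cc(OCc4ccccc4)cc(CP(=O)(OCC)OCC)c3[C@@H]2c2cc(OCc4ccccc4)c3c(c2)[C@@H](c2cc(OCc4ccccc4)cc(OCc4ccccc4)c2)[C@H](c2ccc(OCc4ccccc4)cc2)O3)cc1
F2 | step 24 | (2S,3S)-6-(benzyloxy)-2-Ar-3-[(2R,3R)-DBF-B]-4-[(E)-2-Ar-ethenyl]-2,3-dihydro-1-benzofuran | c1ccccc1COc1ccc([C@H]2Oc3cc(OCc4ccccc4)cc(/C=C/c4ccc(OCc5ccccc5)cc4)c3[C@@H]2c2cc(OCc4ccccc4)c3c(c2)[C@@H](c2cc(OCc4ccccc4)cc(OCc4ccccc4)c2)[C@H](c2ccc(OCc4ccccc4)cc2)O3)cc1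
F3 | step 12 | [4-(benzyloxy)-2-hydroxy-6-{[(TBDPS)oxy]methyl}phenyl][(2S,3R)-DBF-B]methanone | CC(C)(C)[Si](c1ccccc1)(c1ccccc1)OCc1cc(OCc2ccccc2)cc(O)c1C(=O)c1cc(OCc2ccccc2)c2c(c1)[C@@H](c1cc(OCc3ccccc3)cc(OCc3ccccc3)c1)[C@@H](c1ccc(OCc3ccccc3)cc1)O2
F4 | step 12 | [4-(benzyloxy)-2-hydroxy-6-{[(TBDPS)oxy]methyl}phenyl][(2S,3R)-DBF-B]methanol (carbinol epimers) | CC(C)(C)[Si](c1ccccc1)(c1ccccc1)OCc1cc(OCc2ccccc2)cc(O)c1C(O)c1cc(OCc2ccccc2)c2c(c1)[C@@H](c1cc(OCc3ccccc3)cc(OCc3ccccc3)c1)[C@@H](c1ccc(OCc3ccccc3)cc1)O2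
F5 | step 12 | [4-(benzyloxy)benzyl]dimethylsulfonium chloride | C[S+](C)Cc1ccc(OCc2ccccc2)cc1.[Cl-]
F6 | step 12 | (2S,3S)-6-(benzyloxy)-2-Ar-3-[(2S,3R)-DBF-B]-4-{[(TBDPS)oxy]methyl}-2,3-dihydro-1-benzofuran (ring A trans, ring B cis) | c1ccccc1COc1ccc([C@H]2Oc3cc(OCc4ccccc4)cc(CO[Si](c4ccccc4)(c4ccccc4)C(C)(C)C)c3[C@@H]2c2cc(OCc4ccccc4)c3c(c2)[C@@H](c2cc(OCc4ccccc4)cc(OCc4ccccc4)c2)[C@@H](c2ccc(OCc4ccccc4)cc2)O3)cc1
F7 | step 23 | (3S,4S)-1-AB-4-Ar-4-hydroxy-3-Res-butan-2-one | c1ccccc1COc1ccc([C@H]2Oc3cc(OCc4ccccc4)cc(CC(=O)[C@@H](c5cc(OCc6ccccc6)cc(OCc6ccccc6)c5)[C@H](O)c5ccc(OCc6ccccc6)cc5)c3[C@@H]2c2cc(OCc4ccccc4)c3c(c2)[C@@H](c2cc(OCc4ccccc4)cc(OCc4ccccc4)c2)[C@H](c2ccc(OCc4ccccc4)cc2)O3)cc1
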